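The cyclohexane ring (C5–C10) is opened at C5–C6. The equatorial C6 oxygen next to the equatorial C5 isopropenyl group (C4=C3, C15) is a homoallylic alcohol, the signature of a carbonyl-ene reaction. In one operation a Lewis acid joins the C6 aldehyde to C5 of a 2-methylpropenyl group, closes the carbocycle, sets C5 and C6, and leaves the C4=C3 alkene ready for allylic oxidation at C15. The precursor is an acyclic aldehyde carrying the C7 tert-butyl acetate arm, a C8 silyl ether and the fully substituted C10 (vinyl, silyloxymethyl, 2-methylpropenyl). C10 comes from a copper-catalysed SN2′ alkylation and C7/C8 from an Evans syn-aldol.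

Key step: step 12

Remark (numbering, abbreviations): carbocycle C5–C10; C10 bears vinyl C1=C2 and C14H2O; C5 bears C4(=C3)–C15; C6–O; C7 bears C11–C12(=O) with C13 the exocyclic methylene; C8–O; TBDPS = tert-butyldiphenylsilyl, TBS = tert-butyldimethylsilyl.
Remark (design): the C7 arm is carried as a tert-butyl ester and O8 as a TBS ether, because a less hindered ester would lactonise onto O8 right after the aldol and would not survive unmasking of the C6 aldehyde, and the silyl ether must outlast the acid used for lactonisation.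
Assumption: the sense of induction in step 5 is to be fixed in a pilot run; the ligand antipode that gives (R)-10 is used (both antipodes are available).

Step 1
Reactants: 1 but-2-yne-1,4-diol
Product: 2 4-(TBDPS-oxy)but-2-yn-1-ol
Conditions: TBDPSCl (1 equiv), imidazole, 1 (3 equiv), THF/DMF, 0 °C → rt
Reagents that add atoms: tert-butyl(chloro)diphenylsilane, CC(C)(C)[Si](Cl)(c1ccccc1)c1ccccc1
Why: Statistical monosilylation (silyl ether formation) of a symmetrical diol used in excess, the unreacted diol being removed by aqueous wash.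

Step 2
Reactants: 2 4-(TBDPS-oxy)but-2-yn-1-ol
Product: 4 (2Z)-4-(TBDPS-oxy)-3-iodobut-2-en-1-ol, via cyclic alkenylalanate 3 (not isolated)
Conditions: Red-Al, THF, −20 → 0 °C; EtOAc; I2, THF, −78 → 0 °C
Reagents that add atoms: iodine, II
Why: Hydroxyl-directed trans-hydroalumination of the propargylic alcohol places aluminium on the distal alkyne carbon in a five-membered ring, and iodinolysis with retention should give the Z-iodide, the low temperature suppressing β-elimination of the silyloxy group to an allene.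

Step 3
Reactants: 4 (2Z)-4-(TBDPS-oxy)-3-iodobut-2-en-1-ol; 5 2-(2-methylprop-1-en-1-yl)-4,4,5,5-tetramethyl-1,3,2-dioxaborolane
Product: 6 (2E)-3-[(TBDPS-oxy)methyl]-5-methylhexa-2,4-dien-1-ol
Conditions: Pd(dppf)Cl2 (5 mol%), K3PO4, THF/H2O, 50 °C
Reagents that add atoms: none
Why: Suzuki–Miyaura coupling of an alkenyl iodide with an alkenylboronate proceeds with retention, so the geometry of the trisubstituted alkene (CH2OH cis to the new propenyl group) is fixed by the iodide.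

Step 4
Reactants: 6 (2E)-3-[(TBDPS-oxy)methyl]-5-methylhexa-2,4-dien-1-ol
Product: 8 (2E)-1-chloro-3-[(TBDPS-oxy)methyl]-5-methylhexa-2,4-diene, via allylic mesylate 7 (not isolated)
Conditions: MsCl, 2,4,6-collidine, LiCl, DMF, 0 °C; used at once
Reagents that add atoms: lithium chloride, [Li+].[Cl-]
Why: Mesylation with in situ chloride displacement (SN2) under buffered conditions converts primary allylic alcohols into chlorides without allylic transposition or loss of alkene geometry.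

Step 5
Reactants: 8 (2E)-1-chloro-3-[(TBDPS-oxy)methyl]-5-methylhexa-2,4-diene; 9 (1,3-dioxolan-2-ylmethyl)magnesium bromide (commercial 0.5 M solution in THF)
Product: 10 2-{(2R)-2-[(TBDPS-oxy)methyl]-2-ethenyl-4-methylpent-3-en-1-yl}-1,3-dioxolane
Conditions: CuTC (5 mol%), chiral BINOL-phosphoramidite L* (6 mol%), CH2Cl2, −78 °C, slow addition of 9
Reagents that add atoms: none
Why: Copper-catalysed asymmetric allylic alkylation (SN2′) of a γ,γ-disubstituted allylic chloride with a Grignard reagent forms the quaternary C10 and its vinyl group, the ligand selecting the alkene face and the fully substituted ε-carbon disfavouring attack at the far end of the diene.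

Step 6
Reactants: 10 2-{(2R)-2-[(TBDPS-oxy)methyl]-2-ethenyl-4-methylpent-3-en-1-yl}-1,3-dioxolane
Product: 11 (3R)-3-[(TBDPS-oxy)methyl]-3-ethenyl-5-methylhex-4-enal
Conditions: 2 M HCl (aq), THF, rt
Reagents that add atoms: water, O
Why: Acid-catalysed acetal hydrolysis, which the TBDPS ether and the unconjugated alkenes tolerate and which cannot touch the quaternary centre.

Step 7
Reactants: 12 4-tert-butoxy-4-oxobutanoic acid (mono-tert-butyl succinate); 13 (4R)-4-benzyl-1,3-oxazolidin-2-one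
Product: 15 tert-butyl 4-[(4R)-4-benzyl-2-oxo-1,3-oxazolidin-3-yl]-4-oxobutanoate, via mixed pivalic anhydride 14 (not isolated)
Conditions: 12, PivCl, Et3N, THF, −20 °C; then 13, LiCl, rt
Reagents that add atoms: none
Why: N-Acylation of the oxazolidinone through a mixed anhydride is a standard preparation of Evans imides from carboxylic acids.

Step 8
Reactants: 15 tert-butyl 4-[(4R)-4-benzyl-2-oxo-1,3-oxazolidin-3-yl]-4-oxobutanoate; 11 (3R)-3-[(TBDPS-oxy)methyl]-3-ethenyl-5-methylhex-4-enal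
Product: 18 tert-butyl (3R,4S,6R)-3-{[(4R)-4-benzyl-2-oxo-1,3-oxazolidin-3-yl]carbonyl}-6-[(TBDPS-oxy)methyl]-6-ethenyl-4-hydroxy-8-methylnon-7-enoate, via boron enolate 16 (not isolated), via boron aldolate 17 (not isolated)
Conditions: Bu2BOTf, i-Pr2NEt, CH2Cl2, −78 → 0 °C; 11, −78 → 0 °C; pH 7 buffer, MeOH, H2O2, 0 °C
Reagents that add atoms: none
Why: Evans syn-aldol in which the Z-boron enolate reacts through a closed chair on the face away from the benzyl group, setting C7 (R) and C8 (S) as the syn pair dictated by the (R)-auxiliary, while the hindered tert-butyl ester resists attack by the aldolate oxygen.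

Step 9
Reactants: 18 tert-butyl (3R,4S,6R)-3-{[(4R)-4-benzyl-2-oxo-1,3-oxazolidin-3-yl]carbonyl}-6-[(TBDPS-oxy)methyl]-6-ethenyl-4-hydroxy-8-methylnon-7-enoate
Product: 19 tert-butyl (3R,4S,6R)-6-[(TBDPS-oxy)methyl]-6-ethenyl-4-hydroxy-3-[methoxy(methyl)carbamoyl]-8-methylnon-7-enoate
Conditions: MeNH(OMe)·HCl, Me3Al, CH2Cl2, −20 → 0 °C; Rochelle salt
Reagents that add atoms: N,O-dimethylhydroxylamine hydrochloride, CNOC.Cl
Why: Aluminium-amide transamidation of a β-hydroxy imide (Weinreb amide formation) removes the auxiliary without retro-aldol and leaves the tert-butyl ester alone.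

Step 10
Reactants: 19 tert-butyl (3R,4S,6R)-6-[(TBDPS-oxy)methyl]-6-ethenyl-4-hydroxy-3-[methoxy(methyl)carbamoyl]-8-methylnon-7-enoate
Product: 20 tert-butyl (3R,4S,6R)-4-(TBS-oxy)-6-[(TBDPS-oxy)methyl]-6-ethenyl-3-[methoxy(methyl)carbamoyl]-8-methylnon-7-enoate
Conditions: TBSOTf (1.2 equiv), 2,6-lutidine, CH2Cl2, −78 °C
Reagents that add atoms: tert-butyldimethylsilyl trifluoromethanesulfonate, CC(C)(C)[Si](C)(C)OS(=O)(=O)C(F)(F)F
Why: Silylation of the hindered secondary alcohol with a silyl triflate and a hindered base, run cold and with little excess so that the tert-butyl ester is not attacked.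

Step 11
Reactants: 20 tert-butyl (3R,4S,6R)-4-(TBS-oxy)-6-[(TBDPS-oxy)methyl]-6-ethenyl-3-[methoxy(methyl)carbamoyl]-8-methylnon-7-enoate
Product: 22 tert-butyl (3R,4S,6R)-4-(TBS-oxy)-6-[(TBDPS-oxy)methyl]-6-ethenyl-3-formyl-8-methylnon-7-enoate, via tetrahedral aluminium adduct 21 (not isolated)
Conditions: DIBAL-H, THF, −78 °C; Rochelle salt; used directly
Reagents that add atoms: none
Why: Hydride reduction of a Weinreb amide stops at the chelated tetrahedral adduct, which releases the aldehyde only on work-up, so the tert-butyl ester is untouched at −78 °C and the C7 centre never meets base.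

Step 12
Reactants: 22 tert-butyl (3R,4S,6R)-4-(TBS-oxy)-6-[(TBDPS-oxy)methyl]-6-ethenyl-3-formyl-8-methylnon-7-enoate
Product: 24 tert-butyl 2-[(1S,2R,3S,4R,6S)-6-(TBS-oxy)-4-[(TBDPS-oxy)methyl]-4-ethenyl-2-hydroxy-3-(prop-1-en-2-yl)cyclohexyl]acetate, via aluminium alkoxide 23 (not isolated)
Conditions: Me2AlCl (2 equiv), CH2Cl2, −78 → −40 °C; aq. Rochelle salt
Reagents that add atoms: none
Why: Me2AlCl binds the C6 aldehyde, C5 of the trisubstituted alkene attacks the carbonyl carbon while a hydrogen of a C4 methyl group passes to oxygen, so C5–C6 forms and the double bond moves to C4=C3, and the complexed alcohol then loses methane to give the aluminium alkoxide, removing the proton that could start cationic side reactions. The closest known reaction is the Lewis-acid cyclisation of citronellal to isopulegol, a type I intramolecular carbonyl-ene reaction. The six-membered carbocycle C5–C10 closes in the exo mode, with both the carbonyl oxygen and C4 left outside the ring. C5 and C6 are set by a chair transition state shaped by the existing centres: the C7 arm, the C8 silyl ether and the C10 vinyl group sit equatorial, the C10 silyloxymethyl group is axial, and the aldehyde oxygen goes equatorial to avoid a 1,3-diaxial clash with it, which puts the new isopropenyl group equatorial and trans to O6. The step needs diastereoselectivity at two centres and chemoselectivity between the two alkenes on C10, and the latter is secured because the vinyl group has no allylic hydrogen and could react only through a seven-membered ring or a primary cation.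

Step 13
Reactants: 24 tert-butyl 2-[(1S,2R,3S,4R,6S)-6-(TBS-oxy)-4-[(TBDPS-oxy)methyl]-4-ethenyl-2-hydroxy-3-(prop-1-en-2-yl)cyclohexyl]acetate
Product: 25 (3aS,4S,6R,7S,7aR)-4-(TBS-oxy)-6-[(TBDPS-oxy)methyl]-6-ethenyl-7-(prop-1-en-2-yl)hexahydro-1-benzofuran-2(3H)-one
Conditions: CSA (20 mol%), toluene, rt → 50 °C
Reagents that add atoms: none
Why: Acid-catalysed lactonisation (intramolecular transesterification) of the γ-hydroxy tert-butyl ester can close only onto O6 because O8 is silylated, and the trans ring fusion follows from the C6/C7 configuration already in place.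

Step 14
Reactants: 25 (3aS,4S,6R,7S,7aR)-4-(TBS-oxy)-6-[(TBDPS-oxy)methyl]-6-ethenyl-7-(prop-1-en-2-yl)hexahydro-1-benzofuran-2(3H)-one
Product: 29 (3aS,4S,6R,7S,7aR)-4-(TBS-oxy)-6-[(TBDPS-oxy)methyl]-6-ethenyl-3-methylidene-7-(prop-1-en-2-yl)hexahydro-1-benzofuran-2(3H)-one, via lithium enolate 26 (not isolated), via Mannich base 27 (not isolated), via ammonium iodide 28 (not isolated)
Conditions: LDA, THF, −78 °C; CH2=NMe2+ I−, −78 → 0 °C; MeI, MeOH, rt; NaHCO3 (aq), EtOAc, rt
Reagents that add atoms: Eschenmoser's salt (N,N-dimethylmethyleneiminium iodide), C=[N+](C)C.[I-]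
Why: α-Methylenation by Mannich alkylation of the lactone enolate followed by quaternisation and β-elimination, C11 being the only enolisable position and C7 not being epimerised by these bases.

Step 15
Reactants: 29 (3aS,4S,6R,7S,7aR)-4-(TBS-oxy)-6-[(TBDPS-oxy)methyl]-6-ethenyl-3-methylidene-7-(prop-1-en-2-yl)hexahydro-1-benzofuran-2(3H)-one
Product: 30 (3aS,4S,6R,7S,7aR)-4-(TBS-oxy)-6-[(TBDPS-oxy)methyl]-6-ethenyl-7-(3-hydroxyprop-1-en-2-yl)-3-methylidenehexahydro-1-benzofuran-2(3H)-one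
Conditions: SeO2 (0.5 equiv), t-BuOOH, CH2Cl2, rt
Reagents that add atoms: selenium dioxide, O=[Se]=O (catalytic oxygen carrier); tert-butyl hydroperoxide, CC(C)(C)OO (stoichiometric oxygen source)
Why: Selenium dioxide allylic oxidation (ene reaction then [2,3]-shift) hydroxylates the methyl group of the 1,1-disubstituted alkene and returns the double bond to C4=C3, the vinyl group having no allylic hydrogen and the conjugated methylene being too electron-poor to react.

Step 16
Reactants: 30 (3aS,4S,6R,7S,7aR)-4-(TBS-oxy)-6-[(TBDPS-oxy)methyl]-6-ethenyl-7-(3-hydroxyprop-1-en-2-yl)-3-methylidenehexahydro-1-benzofuran-2(3H)-one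
Product: 31 (3aR,4S,6R,7S,7aR)-6-[(TBDPS-oxy)methyl]-6-ethenyl-4-hydroxy-7-(3-hydroxyprop-1-en-2-yl)-3-methylidenehexahydro-1-benzofuran-2(3H)-one
Conditions: HF·pyridine, pyridine/THF, 0 °C → rt
Reagents that add atoms: none
Why: Selective desilylation, since buffered HF cleaves a secondary TBS ether much faster than a neopentyl primary TBDPS ether and does not add to the α-methylene lactone.

Step 17
Reactants: 31 (3aR,4S,6R,7S,7aR)-6-[(TBDPS-oxy)methyl]-6-ethenyl-4-hydroxy-7-(3-hydroxyprop-1-en-2-yl)-3-methylidenehexahydro-1-benzofuran-2(3H)-one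
Product: 32 (3aR,4S,6R,7S,7aR)-7-[3-(acetyloxy)prop-1-en-2-yl]-6-[(TBDPS-oxy)methyl]-6-ethenyl-3-methylidene-2-oxooctahydro-1-benzofuran-4-yl acetate
Conditions: Ac2O, pyridine, DMAP (cat.), CH2Cl2, rt
Reagents that add atoms: acetic anhydride, CC(=O)OC(C)=O
Why: DMAP-catalysed acetylation of the secondary O8 and the primary allylic O15 hydroxyls while O14 stays silylated.

Step 18
Reactants: 32 (3aR,4S,6R,7S,7aR)-7-[3-(acetyloxy)prop-1-en-2-yl]-6-[(TBDPS-oxy)methyl]-6-ethenyl-3-methylidene-2-oxooctahydro-1-benzofuran-4-yl acetate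
Product: 33 (3aR,4S,6R,7S,7aR)-7-[3-(acetyloxy)prop-1-en-2-yl]-6-ethenyl-6-(hydroxymethyl)-3-methylidene-2-oxooctahydro-1-benzofuran-4-yl acetate (CNP0240658.1)
Conditions: TBAF/AcOH (1:1), THF, 0 °C → rt
Reagents that add atoms: none
Why: Fluoride desilylation of the TBDPS ether, buffered with acetic acid so that acetate migration and conjugate addition to the α-methylene lactone are suppressed.

Compound list
1 | but-2-yne-1,4-diol | OCC#CCO | starting material
2 | 4-(TBDPS-oxy)but-2-yn-1-ol | OCC#CCO[Si](c1ccccc1)(c1ccccc1)C(C)(C)C | intermediate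
3 | cyclic alkenylalanate, sodium salt (Al bound to O and to the carbon bearing CH2OTBDPS, two 2-methoxyethoxy ligands) | [Na+].COCCO[Al-]1(OCCOC)OCC=C1CO[Si](c1ccccc1)(c1ccccc1)C(C)(C)C | intermediate
4 | (2Z)-4-(TBDPS-oxy)-3-iodobut-2-en-1-ol | OC/C=C(I)/CO[Si](c1ccccc1)(c1ccccc1)C(C)(C)C | intermediate
5 | 2-(2-methylprop-1-en-1-yl)-4,4,5,5-tetramethyl-1,3,2-dioxaborolane | CC(C)=CB1OC(C)(C)C(C)(C)O1 | starting material
6 | (2E)-3-[(TBDPS-oxy)methyl]-5-methylhexa-2,4-dien-1-ol | OC/C=C(/CO[Si](c1ccccc1)(c1ccccc1)C(C)(C)C)C=C(C)C | intermediate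
7 | methanesulfonate of 6 | CS(=O)(=O)OC/C=C(/CO[Si](c1ccccc1)(c1ccccc1)C(C)(C)C)C=C(C)C | intermediate
8 | (2E)-1-chloro-3-[(TBDPS-oxy)methyl]-5-methylhexa-2,4-diene | ClC/C=C(/CO[Si](c1ccccc1)(c1ccccc1)C(C)(C)C)C=C(C)C | intermediate
9 | (1,3-dioxolan-2-ylmethyl)magnesium bromide | Br[Mg]CC1OCCO1 | starting material
10 | 2-{(2R)-2-[(TBDPS-oxy)methyl]-2-ethenyl-4-methylpent-3-en-1-yl}-1,3-dioxolane | C=C[C@](CO[Si](c1ccccc1)(c1ccccc1)C(C)(C)C)(CC1OCCO1)C=C(C)C | intermediate
11 | (3R)-3-[(TBDPS-oxy)methyl]-3-ethenyl-5-methylhex-4-enal | C=C[C@](CO[Si](c1ccccc1)(c1ccccc1)C(C)(C)C)(CC=O)C=C(C)C | intermediate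
12 | 4-tert-butoxy-4-oxobutanoic acid | CC(C)(C)OC(=O)CCC(=O)O | starting material
13 | (4R)-4-benzyl-1,3-oxazolidin-2-one | O=C1N[C@H](Cc2ccccc2)CO1 | starting material
14 | mixed anhydride of 12 with pivalic acid | CC(C)(C)OC(=O)CCC(=O)OC(=O)C(C)(C)C | intermediate
15 | tert-butyl 4-[(4R)-4-benzyl-2-oxo-1,3-oxazolidin-3-yl]-4-oxobutanoate | CC(C)(C)OC(=O)CCC(=O)N1[C@H](Cc2ccccc2)COC1=O | intermediate
16 | (Z)-dibutylboron enolate of 15 | CCCCB(CCCC)O/C(N1[C@H](Cc2ccccc2)COC1=O)=C\CC(=O)OC(C)(C)C | intermediate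
17 | O8-dibutylboron aldolate of 18 | C=C[C@](CO[Si](c1ccccc1)(c1ccccc1)C(C)(C)C)(C[C@H](OB(CCCC)CCCC)[C@@H](CC(=O)OC(C)(C)C)C(=O)N1[C@H](Cc2ccccc2)COC1=O)C=C(C)C | intermediate
18 | tert-butyl (3R,4S,6R)-3-{[(4R)-4-benzyl-2-oxo-1,3-oxazolidin-3-yl]carbonyl}-6-[(TBDPS-oxy)methyl]-6-ethenyl-4-hydroxy-8-methylnon-7-enoate | C=C[C@](CO[Si](c1ccccc1)(c1ccccc1)C(C)(C)C)(C[C@H](O)[C@@H](CC(=O)OC(C)(C)C)C(=O)N1[C@H](Cc2ccccc2)COC1=O)C=C(C)C | intermediate
19 | tert-butyl (3R,4S,6R)-6-[(TBDPS-oxy)methyl]-6-ethenyl-4-hydroxy-3-[methoxy(methyl)carbamoyl]-8-methylnon-7-enoate | C=C[C@](CO[Si](c1ccccc1)(c1ccccc1)C(C)(C)C)(C[C@H](O)[C@@H](CC(=O)OC(C)(C)C)C(=O)N(C)OC)C=C(C)C | intermediate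
20 | tert-butyl (3R,4S,6R)-4-(TBS-oxy)-6-[(TBDPS-oxy)methyl]-6-ethenyl-3-[methoxy(methyl)carbamoyl]-8-methylnon-7-enoate | C=C[C@](CO[Si](c1ccccc1)(c1ccccc1)C(C)(C)C)(C[C@H](O[Si](C)(C)C(C)(C)C)[C@@H](CC(=O)OC(C)(C)C)C(=O)N(C)OC)C=C(C)C | intermediate
21 | diisobutylaluminium hemiaminal adduct of 20 (new carbinol centre undefined) | C=C[C@](CO[Si](c1ccccc1)(c1ccccc1)C(C)(C)C)(C[C@H](O[Si](C)(C)C(C)(C)C)[C@@H](CC(=O)OC(C)(C)C)C(O[Al](CC(C)C)CC(C)C)N(C)OC)C=C(C)C | intermediate
22 | tert-butyl (3R,4S,6R)-4-(TBS-oxy)-6-[(TBDPS-oxy)methyl]-6-ethenyl-3-formyl-8-methylnon-7-enoate (key-step precursor; 7R,8S,10R) | C=C[C@](CO[Si](c1ccccc1)(c1ccccc1)C(C)(C)C)(C[C@H](O[Si](C)(C)C(C)(C)C)[C@@H](CC(=O)OC(C)(C)C)C=O)C=C(C)C | intermediate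
23 | O6-chloro(methyl)aluminium alkoxide of 24 | C=C[C@]1(CO[Si](c2ccccc2)(c2ccccc2)C(C)(C)C)C[C@H](O[Si](C)(C)C(C)(C)C)[C@@H](CC(=O)OC(C)(C)C)[C@H](O[Al](C)Cl)[C@H]1C(=C)C | intermediate
24 | tert-butyl 2-[(1S,2R,3S,4R,6S)-6-(TBS-oxy)-4-[(TBDPS-oxy)methyl]-4-ethenyl-2-hydroxy-3-(prop-1-en-2-yl)cyclohexyl]acetate (key-step product; 5S,6R,7S,8S,10R) | C=C[C@]1(CO[Si](c2ccccc2)(c2ccccc2)C(C)(C)C)C[C@H](O[Si](C)(C)C(C)(C)C)[C@@H](CC(=O)OC(C)(C)C)[C@H](O)[C@H]1C(=C)C | intermediate
25 | (3aS,4S,6R,7S,7aR)-4-(TBS-oxy)-6-[(TBDPS-oxy)methyl]-6-ethenyl-7-(prop-1-en-2-yl)hexahydro-1-benzofuran-2(3H)-one | C=C[C@]1(CO[Si](c2ccccc2)(c2ccccc2)C(C)(C)C)C[C@H](O[Si](C)(C)C(C)(C)C)[C@H]2CC(=O)O[C@@H]2[C@H]1C(=C)C | intermediate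
26 | lithium enolate of 25 | C=C[C@]1(CO[Si](c2ccccc2)(c2ccccc2)C(C)(C)C)C[C@H](O[Si](C)(C)C(C)(C)C)[C@H]2C=C([O-])O[C@@H]2[C@H]1C(=C)C.[Li+] | intermediate
27 | 3-[(dimethylamino)methyl] derivative of 25 (C11 epimers) | C=C[C@]1(CO[Si](c2ccccc2)(c2ccccc2)C(C)(C)C)C[C@H](O[Si](C)(C)C(C)(C)C)[C@H]2C(CN(C)C)C(=O)O[C@@H]2[C@H]1C(=C)C | intermediate
28 | trimethylammonium iodide derived from 27 | C=C[C@]1(CO[Si](c2ccccc2)(c2ccccc2)C(C)(C)C)C[C@H](O[Si](C)(C)C(C)(C)C)[C@H]2C(C[N+](C)(C)C)C(=O)O[C@@H]2[C@H]1C(=C)C.[I-] | intermediate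
29 | (3aS,4S,6R,7S,7aR)-4-(TBS-oxy)-6-[(TBDPS-oxy)methyl]-6-ethenyl-3-methylidene-7-(prop-1-en-2-yl)hexahydro-1-benzofuran-2(3H)-one | C=C[C@]1(CO[Si](c2ccccc2)(c2ccccc2)C(C)(C)C)C[C@H](O[Si](C)(C)C(C)(C)C)[C@H]2C(=C)C(=O)O[C@@H]2[C@H]1C(=C)C | intermediate
30 | (3aS,4S,6R,7S,7aR)-4-(TBS-oxy)-6-[(TBDPS-oxy)methyl]-6-ethenyl-7-(3-hydroxyprop-1-en-2-yl)-3-methylidenehexahydro-1-benzofuran-2(3H)-one | C=C[C@]1(CO[Si](c2ccccc2)(c2ccccc2)C(C)(C)C)C[C@H](O[Si](C)(C)C(C)(C)C)[C@H]2C(=C)C(=O)O[C@@H]2[C@H]1C(=C)CO | intermediate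
31 | (3aR,4S,6R,7S,7aR)-6-[(TBDPS-oxy)methyl]-6-ethenyl-4-hydroxy-7-(3-hydroxyprop-1-en-2-yl)-3-methylidenehexahydro-1-benzofuran-2(3H)-one | C=C[C@]1(CO[Si](c2ccccc2)(c2ccccc2)C(C)(C)C)C[C@H](O)[C@H]2C(=C)C(=O)O[C@@H]2[C@H]1C(=C)CO | intermediate
32 | (3aR,4S,6R,7S,7aR)-7-[3-(acetyloxy)prop-1-en-2-yl]-6-[(TBDPS-oxy)methyl]-6-ethenyl-3-methylidene-2-oxooctahydro-1-benzofuran-4-yl acetate | C=C[C@]1(CO[Si](c2ccccc2)(c2ccccc2)C(C)(C)C)C[C@H](OC(C)=O)[C@H]2C(=C)C(=O)O[C@@H]2[C@H]1C(=C)COC(C)=O | intermediate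
33 | (3aR,4S,6R,7S,7aR)-7-[3-(acetyloxy)prop-1-en-2-yl]-6-ethenyl-6-(hydroxymethyl)-3-methylidene-2-oxooctahydro-1-benzofuran-4-yl acetate (5S,6R,7R,8S,10R) | C=C[C@]1(CO)C[C@H](OC(C)=O)[C@H]2C(=C)C(=O)O[C@@H]2[C@H]1C(=C)COC(C)=O | target

Total step count: 18. Longest linear sequence: 17 steps (steps 1–6, then 8–18); step 7 is a one-step side branch.

Steps most likely to fail

Step 5. The catalyst may discriminate poorly between the two faces of the alkene, because the two C10 substituents are of similar size. Direct SN2 substitution may also compete, and the THF brought in with the Grignard solution would make both worse. The fallback sets out from dienol 6 and builds the same quaternary carbon without a catalyst. A Johnson–Claisen rearrangement (triethyl orthoacetate, cat. propionic acid, 140 °C) should give racemic ethyl 3-[(TBDPS-oxy)methyl]-3-ethenyl-5-methylhex-4-enoate F1. DIBAL-H at −78 °C should then give the racemic form of aldehyde 11, racemic 3-[(TBDPS-oxy)methyl]-3-ethenyl-5-methylhex-4-enal F2. The aldol of step 8 with imide 15 then serves as the resolving step: it should give 18 together with its C10 epimer, the (3R,4S,6S)-aldol adduct F3, and the two are to be separated by chromatography. The route is rejoined at 18.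

Step 12. The aldehyde–Lewis acid complex may leave the concerted pathway for a stepwise Prins manifold, with chloride capture or unselective proton loss from the C4 cation, or may lose silanol across C7–C8. The fallback sets out from aldehyde 22 and accepts the cation instead of avoiding it. TiCl4 in CH2Cl2 at −78 °C should close the same chair with chloride capture at C4 to give the tertiary chloride tert-butyl 2-[6-(TBS-oxy)-4-[(TBDPS-oxy)methyl]-3-(2-chloropropan-2-yl)-4-ethenyl-2-hydroxycyclohexyl]acetate F4. Dehydrochlorination with DBU in toluene at 90 °C should then remove a methyl hydrogen in preference to the hindered ring methine. The route is rejoined at 24.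

Step 13. Acid strong enough to activate the tert-butyl ester may also strip the O8 silyl ether, which would open the way to the isomeric lactone on O8, or may shift the isopropenyl double bond. The fallback sets out from 24 and separates ester cleavage from ring closure. TMSOTf/2,6-lutidine (CH2Cl2, 0 °C) should convert the tert-butyl ester into a silyl ester and cap O6, giving the bis(trimethylsilyl) derivative (O6-TMS ether, TMS ester) F5. Mild hydrolysis (K2CO3, MeOH/H2O, then citric acid) should free the hydroxy acid 2-[6-(TBS-oxy)-4-[(TBDPS-oxy)methyl]-4-ethenyl-2-hydroxy-3-(prop-1-en-2-yl)cyclohexyl]acetic acid F6. Carbodiimide lactonisation (EDC·HCl, DMAP, CH2Cl2) under basic conditions then closes the ring. The route is rejoined at 25.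

Further compounds
F1 | step 5 | racemic ethyl 3-[(TBDPS-oxy)methyl]-3-ethenyl-5-methylhex-4-enoate | CCOC(=O)CC(C=C)(CO[Si](c1ccccc1)(c1ccccc1)C(C)(C)C)C=C(C)C
F2 | step 5 | racemic 3-[(TBDPS-oxy)methyl]-3-ethenyl-5-methylhex-4-enal | O=CCC(C=C)(CO[Si](c1ccccc1)(c1ccccc1)C(C)(C)C)C=C(C)C
F3 | step 5 | tert-butyl (3R,4S,6S)-3-{[(4R)-4-benzyl-2-oxo-1,3-oxazolidin-3-yl]carbonyl}-6-[(TBDPS-oxy)methyl]-6-ethenyl-4-hydroxy-8-methylnon-7-enoate (C10 epimer of 18) | C=C[C@@](CO[Si](c1ccccc1)(c1ccccc1)C(C)(C)C)(C[C@H](O)[C@@H](CC(=O)OC(C)(C)C)C(=O)N1[C@H](Cc2ccccc2)COC1=O)C=C(C)C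
F4 | step 12 | tert-butyl 2-[6-(TBS-oxy)-4-[(TBDPS-oxy)methyl]-3-(2-chloropropan-2-yl)-4-ethenyl-2-hydroxycyclohexyl]acetate (ring configuration as in 24) | C=C[C@]1(CO[Si](c2ccccc2)(c2ccccc2)C(C)(C)C)C[C@H](O[Si](C)(C)C(C)(C)C)[C@@H](CC(=O)OC(C)(C)C)[C@H](O)[C@H]1C(C)(C)Cl
F5 | step 13 | trimethylsilyl 2-[6-(TBS-oxy)-4-[(TBDPS-oxy)methyl]-4-ethenyl-3-(prop-1-en-2-yl)-2-(trimethylsilyloxy)cyclohexyl]acetate (ring configuration as in 24) | C=C[C@]1(CO[Si](c2ccccc2)(c2ccccc2)C(C)(C)C)C[C@H](O[Si](C)(C)C(C)(C)C)[C@@H](CC(=O)O[Si](C)(C)C)[C@H](O[Si](C)(C)C)[C@H]1C(=C)C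
F6 | step 13 | 2-[6-(TBS-oxy)-4-[(TBDPS-oxy)methyl]-4-ethenyl-2-hydroxy-3-(prop-1-en-2-yl)cyclohexyl]acetic acid (ring configuration as in 24) | C=C[C@]1(CO[Si](c2ccccc2)(c2ccccc2)C(C)(C)C)C[C@H](O[Si](C)(C)C(C)(C)C)[C@@H](CC(=O)O)[C@H](O)[C@H]1C(=C)C
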